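The numbers are assumed; the run is a simulation.

With 0.800 equiv of partner against one equivalent of starting material, target cannot reach the whole charge, and second substrate and third substrate draw on the same partner.

the same everywhere: starting material 0.25 M; partner 0.800 equiv; protic impurity 0.0500 M; time 40 s
- Thursday's: second substrate 0.500 equiv (fed, over 15 s); third substrate 1.00 equiv; the addition at −10 °C, then warmed to 20 °C; the feed brings no volume worth counting
- Friday's: second substrate 0.500 equiv; third substrate 1.00 equiv; everything together at the start; temperature 20 °C
- Sunday's: second substrate 0.500 equiv; third substrate 1.00 equiv; everything together at the start at −10 °C, warmed to 20 °C at 15 s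
- Tuesday's: second substrate 0.500 equiv; third substrate 1.00 equiv (in portions, 4, over 15 s); first portion at the start, last at 15 s; temperature 20 °C
- Wednesday's: second substrate 0.500 equiv (fed, over 15 s); third substrate 1.00 equiv; all else is in the flask from the start; the feed brings no volume worth counting; temperature 20 °C

    starting material + partner → target (k1 = 0.56 M⁻¹ s⁻¹, Ea1 = 62.0 kJ mol⁻¹)
    second substrate + partner → second product (k2 = 1.1 M⁻¹ s⁻¹, Ea2 = 36.0 kJ mol⁻¹)
    third substrate + partner → third product (k3 = 1.6 M⁻¹ s⁻¹, Ea3 = 58.0 kJ mol⁻¹)
    third substrate + protic impurity → quenched substrate (k4 = 2.6 M⁻¹ s⁻¹, Ea4 = 58.0 kJ mol⁻¹)
    partner → decomposed reagent (k5 = 0.067 s⁻¹, Ea5 = 66.0 kJ mol⁻¹)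
    (constants at 20 °C)

* the flask with the highest amount of target, in percent of the starting material charged ("all alike" if they lie within 1.5 percentage points) (Thursday's / Friday's / Sunday's / Tuesday's / Wednesday's / all alike)
* final target, as a percentage of the starting material charged, in Thursday's
* final target, as a percentage of the starting material charged, in Friday's
* final target, as a percentage of the starting material charged, in Sunday's
* final target, as a percentage of the starting material charged, in Tuesday's
* final target, as a percentage of the starting material charged, in Wednesday's

- constants are those at 20 °C; use the activation energies for any other temperature

Partner is the limiting reagent, so we follow how it is shared out. Each route takes partner at its rate constant times the concentration of its substrate, and the decomposition takes it at its own constant. Target's share of the partner is the target route's rate over the sum of all these rates, and that share times the partner charged estimates the target.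

Which numbers must be known well? We test this on Tuesday's at the start, with the first portion in, so [third substrate] is 0.0625 M. The target route then runs at 0.140 s⁻¹, the second substrate route at 0.138 s⁻¹, the third substrate route at 0.100 s⁻¹ and the decomposition at 0.067 s⁻¹. Doubling the target constant moves the estimate to 38.3 %. Doubling the others gives 19.2 % for second substrate, 20.6 % for third substrate and 21.9 % for decomposition. In Friday's, third substrate's half-life against impurity alone, with the impurity held at its charge, is 5.3 s, longer than partner's starting half-life of 0.931 s, so we leave the impurity out of the estimate.

The number itself: target's share of the partner at the start of Tuesday's 31.5 % gives 25.2 % for that flask. Partner's starting half-life in Tuesday's, 1.56 s, is shorter than the 5.00 s between portions, so we count the first portion and no other. Friday's, with all its third substrate in, gives 15.0 %. The share should drift upward in Friday's, and in Tuesday's until its second portion, because each substrate competitor meets partner with a larger constant than starting material does. Both substrate competitors also have lower activation energies than the target step, so, with Sunday's starting at −10 °C, we put Sunday's below Friday's, without a figure. We commit to Tuesday's as highest.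

The forecast also names Tuesday's, with 16.8 % for Thursday's, 17.9 % for Friday's, 15.1 % for Sunday's, 27 % for Tuesday's and 21.7 % for Wednesday's. Its ground for the winner is “Portioning keeps the fast third substrate low, and the impurity removes part of it”. Its Tuesday's and Friday's figures stand above our starting-moment estimates.

The simulation gives 16.6 % in Thursday's, 17.4 % in Friday's, 14.9 % in Sunday's, 26.7 % in Tuesday's and 21.3 % in Wednesday's, so Tuesday's is highest. In Tuesday's, half of the second product had formed by 1.61 s and 96 % of it by 8.00 s, against 5.00 s between portions, and the target ended 1.5 percentage points above the estimate. In Wednesday's, second substrate starts at none, so the share at the start, with that route left out, gives an estimate of 18.5 %, and the target in Wednesday's ended at 21.3 %.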